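The amounts were 14 mM of J and 15.4 mM of X, which is 1.10 times J but enters by feed over 1.0 min, with 0.70 mM of D in the flask against 1 mM in the south-east run.

| flask | J | X | D | remark | time |
|---|---|---|---|---|---|
| south-east | 14 mM | 15.4 mM (fed, over 1.0 min) | 1 mM | run made earlier |  |
| flask | 14 mM | 15.4 mM (fed, over 1.0 min) | 0.70 mM |  | 2.0 min |

south-east run (percent of the J charged)

| time / s | G / % | J / % |
|---|---|---|
| 10.0 | 1.3 | 86.7 |
| 15.0 | 0.3 | 76.0 |
| 40.0 | 12.1 | 38.0 |

(scatter of a reading: 0.5 percentage points)

- steps under discussion: J + Q -> Q + E; Q + E <-> Z; X + Z -> Q + G; D -> Q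
- no earlier run changes the charge of D; that part of a forecast is a guess

* amount of G in percent of the J charged, at 25 s, 1.0 min and 2.0 min

I began with J, whose loss comes before G. In the south-east run J fell from 76.0% at 15.0 s to 38.0% at 40.0 s, which read as a pseudo-first-order constant of 0.0277 s⁻¹. Since no earlier run changes D, I guessed proportion to D and took 0.0194 s⁻¹ as the J clock k of the flask, the fractional loss of J per second once catalyst is working. From there I set the time scales of the flask in order.

1. The lag came first. Running the south-east line back to the full charge gave an apparent start of J loss at L = 5.10 s, a value read from scattered readings, and I kept L for the flask, again as a guess.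

2. The J clock came next, with 1/k = 51.5 s, longer than the lag.

3. The feed came third, since its 1.0 min is longer than 1/k. I therefore expected J = exp(−k(t − L)) to stand at 34.5% when the flask's feed stopped and at 10.8% at 2.0 min.

4. G came last. At 40.0 s the south-east run had lost 62.0% of its J and held 12.1% of G, so 49.9% stood between them, as E or Z, while the X fed by then was 73.3% of the J charged.

For G in the flask I reckoned an estimated ceiling, the J lost by this clock, which was 89.2% at 2.0 min.

The forecast gave 1.9%, 19% and 52%, on the ground “I assume both rates scale with D”.

The flask gave 2.02%, 21.0% and 54.9%.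

    J + Q → Q + E (k = 48.0 M⁻¹ s⁻¹)
    Q + E ⇌ Z (K = 100 M⁻¹, k = 3300 M⁻¹ s⁻¹)
    X + Z → Q + G (k = 32.0 M⁻¹ s⁻¹)
    D → Q (k = 0.0880 s⁻¹)

J stood at 8.84% at 2.0 min against my 10.8%, and G lay under my estimated ceiling of 89.2%, with E at 34.6%. Two things acting together held that gap open: Z went back to Q + E, and the run without that back reaction reached 73.5% of G at 2.0 min; and the time was short, for at 20.0 min the J clock put the ceiling at >99.9% and G stood at 99.5%.

The data come from a simulation with constants of no real substance; the scatter is artificial.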